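## Retrosynthetic overview

1. Structural feature: in ring B (C1–C8–C7–C6–C5–C9) the C1–C8 bond ties a bridgehead to the quaternary C8 (methyl, homoprenyl), and the neighbouring C7 carries a replaceable substituent. C6–C7–C8 therefore maps onto a cis-2,3-epoxyneryl chain on C5. Ring A (C1–C2–C3–C4–C5–C9) maps onto a Birch diene with two like enol ethers, C9=C1 and C4=C3, on either side of C5.
2. Late disconnections: catechol silyl ethers and the C4 O-methyl group; C3–aroyl (vinyl lithiation, acylation); C7–prenyl (Keck allylation of a C7 thionocarbonate, then cross-metathesis); C1–prenyl (bridgehead lithiation); C2 carbonyl (allylic oxidation).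
3. Key disconnection: C1–C8, made when a silyl triflate opens the epoxide at its tertiary carbon under attack by one of the two enol ethers.
4. Precursor: the quaternary C5 comes from two successive alkylations of lithiated 1,5-dimethoxycyclohexa-1,4-diene, first with (S)-lavandulyl iodide (Evans alkylation), then with epoxyneryl bromide (Sharpless epoxidation of nerol).
5. Ring order: the carbocycle that becomes ring A comes from 1,3-dimethoxybenzene, ring B is closed in the key step, and no other ring is kept.

Key step: step 10

Numbering: C1 and C5 are the bridgeheads, C2–C3–C4 is the enolised diketone bridge, C6–C7–C8 is the saturated bridge, and C9 is the ketone bridge. "Equatorial" and "axial" refer to chair ring B.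

Assumption: the enolised triketone is treated as the C4-enol/C2-keto tautomer drawn in the target SMILES; the tautomers interconvert and count as one compound.

## Route

Step 1
Reactants: 1 (S)-4-benzyl-1,3-oxazolidin-2-one; 2 3-methylbut-2-enoyl chloride
Product: 4 (S)-4-benzyl-3-(3-methylbut-2-enoyl)-1,3-oxazolidin-2-one, via N-lithio oxazolidinone 3 (not isolated)
Conditions: n-BuLi, THF, −78 °C; then 2, −78 → 0 °C
Reagents that add atoms: none
Why: N-acylation of a lithiated Evans auxiliary by an acid chloride is fast at low temperature and touches no stereocentre.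

Step 2
Reactants: 4 (S)-4-benzyl-3-(3-methylbut-2-enoyl)-1,3-oxazolidin-2-one; 5 prenyl bromide (1-bromo-3-methylbut-2-ene)
Product: 7 (4S)-4-benzyl-3-[(2S)-5-methyl-2-(prop-1-en-2-yl)hex-4-enoyl]-1,3-oxazolidin-2-one, via sodium (Z)-dienolate 6 (not isolated)
Conditions: NaHMDS, THF, −78 °C; then 5, −78 → −30 °C
Reagents that add atoms: none
Why: In this deconjugative Evans alkylation, γ-deprotonation of the s-cis enoyl imide gives the chelated (Z)-dienolate, which is alkylated at its α-carbon on the face away from the benzyl group, and this sets the (S) centre of the lavandulyl unit.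

Step 3
Reactants: 7 the alkylated imide
Product: 8 (S)-lavandulol, (2S)-5-methyl-2-(prop-1-en-2-yl)hex-4-en-1-ol
Conditions: LiBH4, H2O (1 equiv), Et2O, 0 °C
Reagents that add atoms: none
Why: Reductive cleavage of an N-acyl oxazolidinone by borohydride attacks the exocyclic carbonyl under weakly basic conditions, so the allylic α-centre should be neither epimerised nor moved into conjugation.

Step 4
Reactants: 8 (S)-lavandulol
Product: 9 (S)-lavandulyl iodide, (3S)-3-(iodomethyl)-2,6-dimethylhepta-1,5-diene
Conditions: I2, PPh3, imidazole, CH2Cl2, 0 °C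
Reagents that add atoms: iodine, II
Why: Appel-type iodination is an SN2 displacement at the primary carbon and leaves the neighbouring stereocentre alone.

Step 5
Reactants: 10 1,3-dimethoxybenzene
Product: 11 1,5-dimethoxycyclohexa-1,4-diene
Conditions: Li, NH3(l), t-BuOH, THF, −78 → −33 °C
Reagents that add atoms: none
Why: Birch reduction keeps both donor groups on the remaining double bonds and gives the unconjugated bis(enol ether).

Step 6
Reactants: 11 1,5-dimethoxycyclohexa-1,4-diene; 9 (S)-lavandulyl iodide
Product: 13 6-lavandulyl-1,5-dimethoxycyclohexa-1,4-diene (side-chain centre unchanged in space), via 6-lithio diene 12 (not isolated)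
Conditions: t-BuLi (1.0 equiv), THF, −78 °C; then HMPA, 9, −78 → 0 °C
Reagents that add atoms: none
Why: The CH2 between the two methoxy-bearing carbons is the most acidic site, and the cyclohexadienyl anion undergoes SN2 alkylation at its central carbon, which keeps the 1,4-diene.

Step 7
Reactants: 14 nerol
Product: 15 (2S,3R)-2,3-epoxynerol (CH2OH and homoprenyl cis on the oxirane)
Conditions: Ti(OiPr)4 (cat.), L-(+)-diethyl tartrate (cat.), t-BuOOH, 4 Å MS, CH2Cl2, −20 °C
Reagents that add atoms: tert-butyl hydroperoxide, CC(C)(C)OO
Why: Sharpless asymmetric epoxidation oxidises only the allylic-alcohol alkene; the L-(+)-tartrate fixes the face (2S), and the Z geometry then gives 3R.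

Step 8
Reactants: 15 (2S,3R)-2,3-epoxynerol
Product: 17 epoxyneryl bromide, (2R,3R)-3-(bromomethyl)-2-methyl-2-(4-methylpent-3-enyl)oxirane, via epoxyneryl mesylate 16 (not isolated)
Conditions: MsCl, Et3N, CH2Cl2, −20 °C; then LiBr, THF, 0 °C → rt
Reagents that add atoms: lithium bromide, [Li+].[Br-]
Why: Mesylation followed by SN2 halide displacement at the primary carbon is acid-free, so the trisubstituted epoxide and both of its stereocentres stay intact.

Step 9
Reactants: 13 6-lavandulyl-1,5-dimethoxycyclohexa-1,4-diene; 17 epoxyneryl bromide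
Product: 19 6-lavandulyl-6-(cis-2,3-epoxyneryl)-1,5-dimethoxycyclohexa-1,4-diene, via tertiary dienyllithium 18 (not isolated)
Conditions: s-BuLi, THF, −78 → −30 °C; then 17, −78 → −20 °C
Reagents that add atoms: none
Why: A second dienyl-anion alkylation takes place at the same carbon; the remaining doubly allylic C–H flanked by the two OMe groups is removed, and the activated primary bromide is displaced faster than the epoxide is opened, which builds the quaternary C5.

Step 10
Reactants: 19 6-lavandulyl-6-(cis-2,3-epoxyneryl)-1,5-dimethoxycyclohexa-1,4-diene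
Product: 22 bicyclo[3.3.1]non-3-en-9-one with C5 lavandulyl, C4 OMe, C1–H, C7 OSiMe3 equatorial, C8 methyl equatorial and C8 homoprenyl axial, via C9 oxocarbenium triflate 20 (not isolated), via caged methyl ketal 21 (not isolated)
Conditions: TMSOTf (1.2 equiv), 2,6-lutidine, CH2Cl2, −78 °C; then n-Bu4NI (1.5 equiv), −78 → 0 °C
Reagents that add atoms: trimethylsilyl triflate, C[Si](C)(C)OS(=O)(=O)C(F)(F)F
Why: TMSOTf silylates the epoxide oxygen, the C8–O bond lengthens, and the enol ether carbon C1 attacks C8 from the side opposite the leaving oxygen, which makes C1–C8 and leaves the C9 oxocarbenium ion 20; this is a Lewis-acid-promoted epoxide-opening cyclisation by an enol ether π-nucleophile, a reaction type known for 6,6-disubstituted 1,5-dimethoxycyclohexa-1,4-dienes carrying a trisubstituted 2,3-epoxyalkyl chain. Ring B closes in the 6-endo mode at the epoxide, which beats the 5-exo mode at C7 because the positive charge builds up on the tertiary C8. C7 keeps the configuration set in step 7, C8 is inverted so that the cis epoxide places methyl equatorial and homoprenyl axial, and C1 and C5 are set by the choice between the two diastereotopic enol ethers, since only C9=C1 lets the new ring adopt a chair with the C7–O bond equatorial and antiperiplanar to the incoming C1, whereas the other enol ether would need a boat. The C7 silyl ether oxygen should then add to C9 through the boat form of ring B to give the caged ketal 21, a fast internal quench that keeps the cation away from the axial homoprenyl alkene. Me3SiI formed from the regenerated TMSOTf and iodide re-opens 21, which can ionise only back to 20 because an oxocarbenium ion inside the oxygen bridge would be an anti-Bredt species, and iodide then removes the O-methyl group irreversibly (silyl iodide cleavage of a ketal). The step needs the epoxide to react with the enol ether rather than by proton loss or with the side-chain alkenes, which the higher nucleophilicity and proximity of the enol ether secure, and it needs the C4 enol ether to survive, which the amine buffer secures because methyl enol ethers tolerate Me3SiI in the presence of base.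

Step 11
Reactants: 22 the C7 silyl ether ketone
Product: 23 C2-oxo derivative of 22 (β-methoxy enone C2(=O)–C3H=C4–OMe; C1–H, C7 OSiMe3 and C9 ketone unchanged)
Conditions: t-BuOOH, Pd(OH)2/C (cat.), Cs2CO3, CH2Cl2, 0 °C
Reagents that add atoms: tert-butyl hydroperoxide, CC(C)(C)OO
Why: In this radical allylic oxidation by t-BuOO radicals, the C2–H bonds are the weakest allylic C–H bonds because the derived allyl radical is conjugated with the methoxy oxygen, and the C2 peroxide collapses under base (Kornblum–DeLaMare) to the enone faster than the prenyl-type alkenes are attacked.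

Step 12
Reactants: 23 the vinylogous ester
Product: 25 C3-trimethylsilyl derivative of 23, via C3-lithio enone 24 (not isolated)
Conditions: LiTMP, TMSCl (in situ quench), THF, −78 °C
Reagents that add atoms: chlorotrimethylsilane, C[Si](C)(C)Cl
Why: This is a vinyl lithiation of a β-alkoxy enone with an internal silyl quench; the exposed C3–H is removed faster than the C1–H next to the quaternary C8, and the silyl group blocks C3 for the next step.

Step 13
Reactants: 25 the C3-silylated vinylogous ester; 5 prenyl bromide
Product: 27 C1-prenyl derivative of 25 (quaternary C1), via C1 bridgehead lithium compound 26 (not isolated)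
Conditions: LiTMP, THF, −78 → −20 °C; then 5, −78 °C → rt
Reagents that add atoms: none
Why: In this bridgehead lithiation–alkylation with C3 blocked, the C1–H between the C2 and C9 carbonyls is the only acidic C–H left, and the bicycle holds the pyramidal carbanion so that SN2 attack on prenyl bromide can only give the required C1 configuration.

Step 14
Reactants: 27 the C1-prenylated bis-silyl compound
Product: 28 C7 alcohol (OH equatorial) with free C3–H, C1 prenyl and C4 OMe
Conditions: TBAF, AcOH, THF, 0 °C → rt
Reagents that add atoms: none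
Why: Fluoride desilylation cleaves both the C7 O–Si bond and the C3 vinyl C–Si bond, and the acetic acid buffer keeps the C7 oxygen protonated so that it cannot add to C9 and open the β-diketone by a retro-Claisen reaction.

Step 15
Reactants: 28 the C7 alcohol
Product: 29 C7 O-phenyl thionocarbonate of 28
Conditions: PhOC(S)Cl, DMAP, MeCN, rt → 40 °C
Reagents that add atoms: O-phenyl chlorothionoformate, ClC(=S)Oc1ccccc1
Why: DMAP-mediated thioacylation activates the hindered secondary alcohol without forming an alkoxide, which a xanthate synthesis would require and which would endanger the C1–C9 bond.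

Step 16
Reactants: 29 the C7 thionocarbonate
Product: 30 C7 allyl compound (allyl equatorial, C7–H axial)
Conditions: allylSnBu3 (neat, large excess), Et3B, air, rt
Reagents that add atoms: allyltributylstannane, C=CC[Sn](CCCC)(CCCC)CCCC
Why: In the Keck radical allylation, the stannyl radical adds to C=S, the C7–O bond fragments, and the C7 radical takes the allyl group on the open face of ring B because ring A shields the endo face, which sets C7 with the chain equatorial; neat stannane favours bimolecular capture.

Step 17
Reactants: 30 the C7 allyl compound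
Product: 31 C7 prenyl compound (C1 prenyl, C5 lavandulyl, C8 methyl/homoprenyl, C3–H, C4 OMe)
Conditions: second-generation Hoveyda–Grubbs catalyst (cat.), 2-methylbut-2-ene (excess), CH2Cl2, 40 °C
Reagents that add atoms: 2-methylbut-2-ene, CC=C(C)C
Why: In this olefin cross-metathesis the monosubstituted allyl alkene is the only fast-reacting olefin, exchange at the prenyl-type alkenes is degenerate, and the isopropenyl group next to a tertiary carbon is too hindered to take part.

Step 18
Reactants: 32 3,4-dihydroxybenzoic acid
Product: 33 tert-butyldimethylsilyl 3,4-bis(tert-butyldimethylsilyloxy)benzoate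
Conditions: TBSCl (3.3 equiv), imidazole, DMF, rt
Reagents that add atoms: tert-butyldimethylsilyl chloride, CC(C)(C)[Si](C)(C)Cl
Why: Exhaustive imidazole-promoted silylation protects both phenols and turns the acid into a silyl ester.

Step 19
Reactants: 33 the tris-silyl compound
Product: 34 3,4-bis(tert-butyldimethylsilyloxy)benzoyl chloride
Conditions: (COCl)2, DMF (cat.), CH2Cl2, 0 °C → rt
Reagents that add atoms: oxalyl chloride, O=C(Cl)C(=O)Cl
Why: The Vilsmeier-type chloroiminium reagent converts a silyl ester directly into the acid chloride under neutral conditions that leave aryl silyl ethers intact.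

Step 20
Reactants: 31 the C7 prenyl compound; 34 3,4-bis(tert-butyldimethylsilyloxy)benzoyl chloride
Product: 36 C3-aroyl compound (C4 OMe, catechol as bis-TBS ether), via C3-lithio enone 35 (not isolated)
Conditions: LiTMP, THF, −78 °C; then 34, −78 → −40 °C
Reagents that add atoms: none
Why: With both bridgeheads quaternary, C3–H is the only acidic site of the β-methoxy enone, so vinyl lithiation followed by acylation with an acid chloride gives a ketone that has no enolisable hydrogen to consume base.

Step 21
Reactants: 36 the C3-aroyl methyl enol ether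
Product: 37 C4 enol (bis-TBS ether of the target)
Conditions: LiCl, DMSO, 120 °C, Ar; then cold 0.5 M HCl work-up
Reagents that add atoms: none
Why: In this Krapcho-type SN2 dealkylation, chloride attacks the O-methyl carbon because the leaving group is a stabilised triketone enolate, and the neutral medium avoids acid-induced cyclisation of the enol onto the prenyl groups.

Step 22
Reactants: 37 the bis-TBS ether
Product: 38 target CNP0241026.2
Conditions: TBAF, AcOH, THF, 0 °C, Ar
Reagents that add atoms: none
Why: Buffered fluoride cleaves aryl silyl ethers rapidly at low temperature, and the buffer with exclusion of air protects the free catechol and the enol; no stereocentre is touched.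

## Compound list

1 | (S)-4-benzyl-1,3-oxazolidin-2-one | O=C1N[C@@H](Cc2ccccc2)CO1 | starting material
2 | 3-methylbut-2-enoyl chloride | CC(C)=CC(=O)Cl | starting material
3 | N-lithio derivative of 1 | [Li]N1C(=O)OC[C@@H]1Cc1ccccc1 | intermediate
4 | (S)-4-benzyl-3-(3-methylbut-2-enoyl)-1,3-oxazolidin-2-one | CC(C)=CC(=O)N1C(=O)OC[C@@H]1Cc1ccccc1 | intermediate
5 | prenyl bromide | CC(C)=CCBr | starting material
6 | sodium (Z)-dienolate of 4 | C=C(C)/C=C(\[O-])N1C(=O)OC[C@@H]1Cc1ccccc1.[Na+] | intermediate
7 | (4S)-4-benzyl-3-[(2S)-5-methyl-2-(prop-1-en-2-yl)hex-4-enoyl]-1,3-oxazolidin-2-one | C=C(C)[C@H](CC=C(C)C)C(=O)N1C(=O)OC[C@@H]1Cc1ccccc1 | intermediate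
8 | (S)-lavandulol | C=C(C)[C@H](CC=C(C)C)CO | intermediate
9 | (S)-lavandulyl iodide | C=C(C)[C@H](CC=C(C)C)CI | intermediate
10 | 1,3-dimethoxybenzene | COc1cccc(OC)c1 | starting material
11 | 1,5-dimethoxycyclohexa-1,4-diene | COC1=CCC=C(OC)C1 | intermediate
12 | 6-lithio-1,5-dimethoxycyclohexa-1,4-diene | [Li]C1C(OC)=CCC=C1OC | intermediate
13 | 6-lavandulyl-1,5-dimethoxycyclohexa-1,4-diene | C=C(C)[C@H](CC=C(C)C)CC1C(OC)=CCC=C1OC | intermediate
14 | nerol | OC/C=C(/C)CCC=C(C)C | starting material
15 | (2S,3R)-2,3-epoxynerol | OC[C@@H]1O[C@]1(C)CCC=C(C)C | intermediate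
16 | epoxyneryl mesylate | CS(=O)(=O)OC[C@@H]1O[C@]1(C)CCC=C(C)C | intermediate
17 | epoxyneryl bromide | BrC[C@@H]1O[C@]1(C)CCC=C(C)C | intermediate
18 | 6-lithio-6-lavandulyl-1,5-dimethoxycyclohexa-1,4-diene | C=C(C)[C@H](CC=C(C)C)CC1([Li])C(OC)=CCC=C1OC | intermediate
19 | 6-lavandulyl-6-(cis-2,3-epoxyneryl)-1,5-dimethoxycyclohexa-1,4-diene (key-step precursor) | C=C(C)[C@H](CC=C(C)C)CC1(C[C@@H]2O[C@]2(C)CCC=C(C)C)C(OC)=CCC=C1OC | intermediate
20 | C9 O-methyl oxocarbenium triflate of the bicycle | C=C(C)[C@H](CC=C(C)C)C[C@@]12C[C@H](O[Si](C)(C)C)[C@](C)(CCC=C(C)C)[C@@H](CC=C1OC)C2=[O+]C.[O-]S(=O)(=O)C(F)(F)F | intermediate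
21 | caged methyl ketal (oxygen bridge C7–O–C9, OMe on C9) | C=C(C)[C@H](CC=C(C)C)C[C@@]12C[C@@H]3O[C@@]2(OC)[C@H](CC=C1OC)[C@@]3(C)CCC=C(C)C | intermediate
22 | C7 silyl ether, C9 ketone, C4 methyl enol ether (key-step product) | C=C(C)[C@H](CC=C(C)C)C[C@@]12C[C@H](O[Si](C)(C)C)[C@](C)(CCC=C(C)C)[C@@H](CC=C1OC)C2=O | intermediate
23 | C2-oxo vinylogous ester | C=C(C)[C@H](CC=C(C)C)C[C@@]12C[C@H](O[Si](C)(C)C)[C@](C)(CCC=C(C)C)[C@@H](C(=O)C=C1OC)C2=O | intermediate
24 | C3-lithio derivative of 23 | C=C(C)[C@H](CC=C(C)C)C[C@@]12C[C@H](O[Si](C)(C)C)[C@](C)(CCC=C(C)C)[C@@H](C(=O)C([Li])=C1OC)C2=O | intermediate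
25 | C3-trimethylsilyl vinylogous ester | C=C(C)[C@H](CC=C(C)C)C[C@@]12C[C@H](O[Si](C)(C)C)[C@](C)(CCC=C(C)C)[C@@H](C(=O)C([Si](C)(C)C)=C1OC)C2=O | intermediate
26 | C1-lithio derivative of 25 | C=C(C)[C@H](CC=C(C)C)C[C@@]12C[C@H](O[Si](C)(C)C)[C@](C)(CCC=C(C)C)[C@@]([Li])(C(=O)C([Si](C)(C)C)=C1OC)C2=O | intermediate
27 | C1-prenyl, C3-silyl, C7-silyloxy compound | C=C(C)[C@H](CC=C(C)C)C[C@@]12C[C@H](O[Si](C)(C)C)[C@](C)(CCC=C(C)C)[C@@](CC=C(C)C)(C(=O)C([Si](C)(C)C)=C1OC)C2=O | intermediate
28 | C7 alcohol | C=C(C)[C@H](CC=C(C)C)C[C@@]12C[C@H](O)[C@](C)(CCC=C(C)C)[C@@](CC=C(C)C)(C(=O)C=C1OC)C2=O | intermediate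
29 | C7 O-phenyl thionocarbonate | C=C(C)[C@H](CC=C(C)C)C[C@@]12C[C@H](OC(=S)Oc3ccccc3)[C@](C)(CCC=C(C)C)[C@@](CC=C(C)C)(C(=O)C=C1OC)C2=O | intermediate
30 | C7 allyl compound | C=C(C)[C@H](CC=C(C)C)C[C@@]12C[C@H](CC=C)[C@](C)(CCC=C(C)C)[C@@](CC=C(C)C)(C(=O)C=C1OC)C2=O | intermediate
31 | C7 prenyl compound | C=C(C)[C@H](CC=C(C)C)C[C@@]12C[C@H](CC=C(C)C)[C@](C)(CCC=C(C)C)[C@@](CC=C(C)C)(C(=O)C=C1OC)C2=O | intermediate
32 | 3,4-dihydroxybenzoic acid | O=C(O)c1ccc(O)c(O)c1 | starting material
33 | TBS 3,4-bis(TBS-oxy)benzoate | CC(C)(C)[Si](C)(C)OC(=O)c1ccc(O[Si](C)(C)C(C)(C)C)c(O[Si](C)(C)C(C)(C)C)c1 | intermediate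
34 | 3,4-bis(TBS-oxy)benzoyl chloride | O=C(Cl)c1ccc(O[Si](C)(C)C(C)(C)C)c(O[Si](C)(C)C(C)(C)C)c1 | intermediate
35 | C3-lithio derivative of 31 | C=C(C)[C@H](CC=C(C)C)C[C@@]12C[C@H](CC=C(C)C)[C@](C)(CCC=C(C)C)[C@@](CC=C(C)C)(C(=O)C([Li])=C1OC)C2=O | intermediate
36 | C3-aroyl methyl enol ether, bis-TBS | C=C(C)[C@H](CC=C(C)C)C[C@@]12C[C@H](CC=C(C)C)[C@](C)(CCC=C(C)C)[C@@](CC=C(C)C)(C(=O)C(C(=O)c3ccc(O[Si](C)(C)C(C)(C)C)c(O[Si](C)(C)C(C)(C)C)c3)=C1OC)C2=O | intermediate
37 | C4 enol, bis-TBS ether of the target | C=C(C)[C@H](CC=C(C)C)C[C@@]12C[C@H](CC=C(C)C)[C@](C)(CCC=C(C)C)[C@@](CC=C(C)C)(C(=O)C(C(=O)c3ccc(O[Si](C)(C)C(C)(C)C)c(O[Si](C)(C)C(C)(C)C)c3)=C1O)C2=O | intermediate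
38 | CNP0241026.2 | C=C(C)[C@H](CC=C(C)C)C[C@@]12C[C@H](CC=C(C)C)[C@](C)(CCC=C(C)C)[C@@](CC=C(C)C)(C(=O)C(C(=O)c3ccc(O)c(O)c3)=C1O)C2=O | target

## Step count and risks

Total step count: 22.
Longest linear sequence: 17 steps (steps 1–4, 6, 9–17, 20–22).

Steps most likely to fail:

**Step 10.**
- Risk: during the iodide stage the re-formed C9 cation may be captured by the axial homoprenyl alkene on C8 in a Prins-type closure. The C4 enol ether may be lost to the silyl iodide. Proton loss from the developing C8 cation may divert material to an allylic silyl ether.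
- Fallback: the C–C bond formation is separated from the unmasking of C9. Starting from 19, a catalytic amount of TMSOTf with 2,6-lutidine at −78 °C and a cold amine quench should stop the cascade at the caged methyl ketal 21, which is isolated. The allylic oxidation of step 11, applied to 21, should give the caged ketal vinylogous ester F1. BrBMe2 in CH2Cl2 at −78 °C, a known reagent for ketal cleavage, should open the oxygen bridge and remove the ketal methyl group to give the C7 hydroxy vinylogous ester F2. TMSCl with imidazole returns the material to the route at 23.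

**Step 16.**
- Risk: the C7 radical is a 5-hexenyl-type radical with respect to the homoprenyl alkene on C8, so 5-exo closure may outrun allyl transfer. The axial homoprenyl group may also erode the preference for attack on the open face.
- Fallback: allyl transfer is replaced by a much faster polar-matched radical trap. Starting from 29, a Giese addition (Bu3SnH added slowly, AIBN, excess methyl vinyl ketone, benzene, 80 °C) should give the C7 3-oxobutyl compound F3, again by attack on the open face. MeTi(OiPr)3 at low temperature should add only to the unhindered methyl ketone and give the C7 3-hydroxy-3-methylbutyl compound F4. Dehydration with the Burgess reagent towards the more substituted alkene returns the material to the route at 31 and makes step 17 unnecessary.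

**Step 13.**
- Risk: capture of the hindered bridgehead carbanion next to the quaternary C8 may be slower than proton return from tetramethylpiperidine, or slower than base-induced 1,4-elimination of HBr from prenyl bromide.
- Fallback: the C1–C bond is made with a three-carbon unit and the chain end is built afterwards. Starting from 25, lithiation as in step 13 and capture with allyl iodide, which is smaller and cannot undergo that elimination, should give the C1 allyl compound F5. Cross-metathesis with 2-methylbut-2-ene under the conditions of step 17 returns the material to the route at 27.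

## Further compounds

F1 | step 10 | caged methyl ketal vinylogous ester (C2 ketone, C7–O–C9 bridge) | C=C(C)[C@H](CC=C(C)C)C[C@@]12C[C@@H]3O[C@@]2(OC)[C@H](C(=O)C=C1OC)[C@@]3(C)CCC=C(C)C
F2 | step 10 | C7 hydroxy vinylogous ester with C1–H | C=C(C)[C@H](CC=C(C)C)C[C@@]12C[C@H](O)[C@](C)(CCC=C(C)C)[C@@H](C(=O)C=C1OC)C2=O
F3 | step 16 | C7 3-oxobutyl compound | C=C(C)[C@H](CC=C(C)C)C[C@@]12C[C@H](CCC(C)=O)[C@](C)(CCC=C(C)C)[C@@](CC=C(C)C)(C(=O)C=C1OC)C2=O
F4 | step 16 | C7 3-hydroxy-3-methylbutyl compound | C=C(C)[C@H](CC=C(C)C)C[C@@]12C[C@H](CCC(C)(C)O)[C@](C)(CCC=C(C)C)[C@@](CC=C(C)C)(C(=O)C=C1OC)C2=O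
F5 | step 13 | C1 allyl, C3 silyl, C7 silyloxy compound | C=C(C)[C@H](CC=C(C)C)C[C@@]12C[C@H](O[Si](C)(C)C)[C@](C)(CCC=C(C)C)[C@@](CC=C)(C(=O)C([Si](C)(C)C)=C1OC)C2=O
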